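The target of this flask comes with a side product, and the ratio of the two is the number to watch on a repeat.

| flask | starting material | reagent | remark | time |
|---|---|---|---|---|
| south | 6.7 mM | 10.5 mM | run made earlier |  |
| south-west | 15 mM | 10.5 mM | run made earlier |  |
| south-east | 10 mM | 5.2 mM | run made earlier |  |
| flask | 10 mM | 10.5 mM |  | 25 min |

| run | time / min | target / % | side product / % |
|---|---|---|---|
| south | 5.00 | 17.1 | 2.1 |
| south | 10.0 | 17.8 | 2.1 |
| south | 15.0 | 17.8 | 2.8 |
| south | 20.0 | 17.8 | 2.5 |
| south | 25.0 | 17.2 | 1.3 |
| south-west | 2.00 | 11.4 | 1.1 |
| south-west | 6.00 | 11.4 | 0.8 |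
| south-west | 12.0 | 12.6 | 1.4 |
| south-west | 20.0 | 11.6 | 1.3 |
| south-west | 25.0 | 12.3 | 2.2 |
| south-east | 5.00 | 15.0 | 0.7 |
| south-east | 10.0 | 16.2 | 1.2 |
| south-east | 15.0 | 15.9 | 0.9 |
| south-east | 20.0 | 15.3 | 1.7 |
| south-east | 25.0 | 15.3 | 0.3 |

(standard deviation of a reading: 0.5 percentage points)



* ratio of target to side product at 0.80 s
* ratio of target to side product at 30 s
* ratio of target to side product at 25 min

The runs show one rung of the ladder and a plateau behind it. The fast rung lies below the earliest sample at 2.00 min, where the south-west run already reads 11.4% target; 0.80 s and 30 s fall on this rung, unseen by any run. From first to last sample the target then moves by 0.9 percentage points in the south-west run, 0.1 points in the south run and 0.3 points in the south-east run, against a scatter of 0.5 points on each reading, so these readings are taken as a plateau and not as a second, slower stage. The flask at 25 min should therefore read like a late sample, and the readings of each run can be pooled, as side-product readings as low as 0.3% require.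

Pooled target over pooled side product:

south: 8.12

south-west: 8.72

south-east: 16.2

Raising the starting material from 6.7 mM to 15 mM at constant reagent barely moves the ratio. At half the reagent, the south-east ratio is twice the south one. The side product thus reads as first order in [reagent], so the ratio times [reagent] charged should hold steady. The mean of this product over the runs, the selectivity concentration (a selectivity factor carrying a unit), is the carried quantity:

selectivity concentration = 87.0 mM

ratio at 25 min = 87.0 mM / 10.5 mM = 8.29

This reckoning gives no number for the fast rung. The forecast gives 10 at 0.80 s, 8.4 at 30 s and 8.4 at 25 min, and says of the earliest time that “kinetic control could push the ratio either way”.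

The flask gives 110 at 0.80 s, 11.5 at 30 s and 9.15 at 25 min, so it starts higher than the forecast and ends near it.

    target ⇌ isomer of the product (K = 0.960, k = 0.0290 s⁻¹)
    reagent + intermediate B ⇌ intermediate D (K = 20.0 M⁻¹, k = 8.40 M⁻¹ s⁻¹)
    starting material → target (k = 0.0800 s⁻¹)
    reagent + intermediate B ⇌ intermediate C (K = 470 M⁻¹, k = 2.70 M⁻¹ s⁻¹)
    2 starting material → self-condensation product (k = 25.0 M⁻¹ s⁻¹)
    intermediate A → side product (k = 0.0300 s⁻¹)
    starting material + reagent ⇌ intermediate A (K = 28.0 M⁻¹, k = 6.00 M⁻¹ s⁻¹)
    intermediate A → intermediate B (k = 0.150 s⁻¹)

On this flask, the ratio times [reagent] comes to 96.1 mM, against the 87.0 mM read from the runs. The neighbouring flask has the same charge but 42 mM reagent, and is reckoned at 2.07 from the runs or 2.29 from this flask's value. It gives 2.27, a product of 95.3 mM. It ends with 11.6% target beside 5.10% side product, where this flask holds 14.7% and 1.60%.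

(The earlier runs and the new flask were generated by integration with made-up constants, noise included.)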